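Assumptions: compounds 1, 3, 9 and 12 and both catalysts are catalogue items. The sense of induction in Step 3 is fixed by one test run, since both ligand antipodes are available from D- and L-tartrate.

## Retrosynthetic overview

1. The last C–C bond formed is C7'–C1', by an sp3–sp2 B-alkyl Suzuki coupling rather than at the ether. It joins a primary alkyl iodide carrying C8/C8' to an aryl bromide that already carries the complete threo 8''-O-4' unit. Global O-debenzylation follows.
2. Key step A: the 8S,8'R core is pseudo-meso. It comes from meso-2,3-dimethylsuccinic anhydride by Rh-catalysed enantioselective desymmetrising arylation with a guaiacyl-zinc reagent. This one C–C bond formation fixes the absolute configuration at both C8 and C8'.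
3. Key step B: the ether is made early by an achiral SN2 reaction, giving a racemic α-aryloxy propiophenone. One Noyori hydrogenation under dynamic kinetic resolution then sets C7'' and C8'' together.
4. Rings: none is constructed, because all three arenes are purchased. The only ring made is the sacrificial anhydride, formed in Step 1 and opened in Step 3.

## Route

**Step 1**
Reactants: 1, meso-2,3-dimethylsuccinic acid
Product: 2, cis-2,3-dimethylsuccinic anhydride, (3R,4S)-3,4-dimethyloxolane-2,5-dione (meso)
Conditions: AcCl (neat), reflux, 2 h; concentrate; recrystallise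
Reagents that add atoms: none
Why: Dehydrative cyclisation of a 1,4-diacid through the mixed anhydride is base-free, so the cis (meso) relationship, which becomes the 8,8' relative configuration, is retained.

**Step 2**
Reactants: 3, 4-bromo-2-methoxyphenol
Product: 4, 1-(benzyloxy)-4-bromo-2-methoxybenzene
Conditions: BnBr, K2CO3, DMF, 60 °C
Reagents that add atoms: benzyl bromide, BrCc1ccccc1
Why: This is a Williamson etherification of an unhindered phenoxide, and no stereocentre is involved.

**Step 3 (key step A)**
Reactants: 2, cis-anhydride; 4, aryl bromide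
Product: 5, (2S,3R)-4-[4-(benzyloxy)-3-methoxyphenyl]-2,3-dimethyl-4-oxobutanoic acid
Conditions: 4, n-BuLi, THF, −78 °C; Zn(OTf)2, to rt; then 2, [Rh(cod)Cl]2 (4 mol %), TADDOL-derived phosphoramidite (8 mol %), THF, 50 °C; aq. HCl work-up; recrystallise the 1-phenylethylammonium salt to ≥99% ee
Reagents that add atoms: none
Why: In this Rh-catalysed enantioselective desymmetrising acyl cross-coupling of a meso anhydride with an in situ arylzinc, the chiral Rh(I) complex inserts into the acyl C–O bond at the carbonyl next to the (R)-carbon, so the anti relative configuration comes from the ring, the choice between enantiotopic carbonyls sets the absolute configuration at C8 and C8', and the neutral conditions do not enolise the product.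

**Step 4**
Reactants: 5, keto acid
Product: 6, (2S,3S)-4-[4-(benzyloxy)-3-methoxyphenyl]-2,3-dimethylbutanoic acid
Conditions: Et3SiH (4 equiv), TFA/CH2Cl2 (1:2), 0 °C to rt, 3 h
Reagents that add atoms: none
Why: In this ionic hydrogenation the p-alkoxy group makes the protonated ketone and the derived benzylic lactone/cation easy to form, and excess silane traps them faster than enolisation or E1 loss of H-8, so both stereocentres are carried through (C3 changes from R to S only because CIP priorities change).

**Step 5**
Reactants: 6, acid
Product: 7, (2S,3S)-4-[4-(benzyloxy)-3-methoxyphenyl]-2,3-dimethylbutan-1-ol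
Conditions: BH3·THF, THF, 0 °C to rt
Reagents that add atoms: none
Why: Borane reduces the carboxylic acid chemoselectively through the acyloxyborane without enolising it, so C8' is not epimerised and the aryl ethers are untouched.

**Step 6**
Reactants: 7, alcohol
Product: 8, 1-(benzyloxy)-4-[(2S,3S)-4-iodo-2,3-dimethylbutyl]-2-methoxybenzene
Conditions: I2, PPh3, imidazole, CH2Cl2, 0 °C to rt
Reagents that add atoms: iodine, II
Why: This Appel-type (Garegg–Samuelsson) iodination is an SN2 reaction at the primary carbon and does not touch either stereocentre.

**Step 7**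
Reactants: 9, 1-(4-hydroxy-3-methoxyphenyl)propan-1-one (propiovanillone)
Product: 10, 1-[4-(benzyloxy)-3-methoxyphenyl]propan-1-one
Conditions: BnBr, K2CO3, acetone, reflux
Reagents that add atoms: benzyl bromide, BrCc1ccccc1
Why: This Williamson etherification masks the ring-C phenol so that it cannot compete in Step 9.

**Step 8**
Reactants: 10, ketone
Product: 11, (±)-1-[4-(benzyloxy)-3-methoxyphenyl]-2-bromopropan-1-one
Conditions: CuBr2 (2.1 equiv), EtOAc/CHCl3 (1:1), reflux
Reagents that add atoms: copper(II) bromide, Br[Cu]Br
Why: CuBr2 α-bromination (King–Ostrum) proceeds through the Cu-bound enol and therefore spares the electron-rich ring, and the racemic product is acceptable because Step 10 is stereoconvergent.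

**Step 9**
Reactants: 11, bromoketone; 12, 4-bromo-2,6-dimethoxyphenol
Product: 13, (±)-1-[4-(benzyloxy)-3-methoxyphenyl]-2-(4-bromo-2,6-dimethoxyphenoxy)propan-1-one
Conditions: K2CO3, 2-butanone, reflux
Reagents that add atoms: none
Why: SN2 displacement of a carbonyl-activated secondary bromide tolerates even the di-ortho-substituted phenoxide, and this is the standard way to make β-ketoether neolignan precursors.

**Step 10 (key step B)**
Reactants: 13, racemic α-aryloxy ketone
Product: 14, (1S,2S)-1-[4-(benzyloxy)-3-methoxyphenyl]-2-(4-bromo-2,6-dimethoxyphenoxy)propan-1-ol (threo)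
Conditions: trans-RuCl2[(S)-xylbinap][(S)-daipen] (0.5 mol %), KOt-Bu (20 mol %), H2 (8 atm), i-PrOH/THF (4:1), 25 °C; chromatography and recrystallisation
Reagents that add atoms: none
Why: Proposed new method: this is a Noyori diphosphine/diamine-Ru hydrogenation under dynamic kinetic resolution, in which alkoxide racemises C8'' quickly through the enolate, the (S,S)-catalyst delivers H to the face that gives (R)-1-phenylethanol from acetophenone (7''S here, because C8'' outranks aryl), and the bulky non-chelating outer-sphere Ru–H/N–H reduces the (S)-ketone faster through a polar Felkin–Anh transition state with OAr anti to hydride, giving the threo (7''S,8''S) alcohol; the closest known reaction types are hydrogenative DKR of α-substituted ketones and α-aryloxy aldehydes with this catalyst family, and the syn-selective DKR reductions of benzoins and α-alkoxy-β-keto esters.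

**Step 11**
Reactants: 8, alkyl iodide; 14, aryl bromide
Product: 15, (1S,2S)-1-[4-(benzyloxy)-3-methoxyphenyl]-2-(4-{(2R,3S)-4-[4-(benzyloxy)-3-methoxyphenyl]-2,3-dimethylbutyl}-2,6-dimethoxyphenoxy)propan-1-ol
Conditions: 8, t-BuLi (2.1 equiv), Et2O, −78 °C; B-MeO-9-BBN, THF, −78 °C to rt; then 14, Pd(dppf)Cl2 (5 mol %), aq. K3PO4 (3 M), DMF, 50 °C
Reagents that add atoms: none
Why: In this B-alkyl Suzuki–Miyaura coupling through the alkyl-9-BBN borinate, I/Li exchange is much faster than attack on the ethers, the C–Br bond has no ortho substituents, dppf suppresses β-hydride elimination, the free 7''-OH is tolerated, and no stereocentre takes part.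

**Step 12**
Reactants: 15, bis-benzyl ether
Product: 16, target, (+)-(7''S,8S,8'R,8''S)-4,4''-dihydroxy-3,3',3'',5'-tetramethoxy-4',8''-oxy-8,8'-sesquineolignan-7''-ol
Conditions: H2 (1 atm), 10% Pd/C, EtOAc/EtOH, rt, neutral; stop after 2 equiv of H2
Reagents that add atoms: none
Why: Hydrogenolysis cleaves the two aryl benzyl ethers much faster than a free secondary benzylic alcohol under acid-free conditions, and the non-benzylic C8''–OAr bond is inert, so all four stereocentres are retained.

## Compound list

| No. | Name | SMILES | Role |
|---|---|---|---|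
| 1 | meso-2,3-dimethylsuccinic acid | OC(=O)[C@H](C)[C@H](C)C(=O)O | starting material |
| 2 | cis-2,3-dimethylsuccinic anhydride | O1C(=O)[C@H](C)[C@H](C)C1=O | intermediate |
| 3 | 4-bromo-2-methoxyphenol | COc1cc(Br)ccc1O | starting material |
| 4 | 1-(benzyloxy)-4-bromo-2-methoxybenzene | COc1cc(Br)ccc1OCc1ccccc1 | intermediate |
| 5 | (2S,3R)-4-[4-(benzyloxy)-3-methoxyphenyl]-2,3-dimethyl-4-oxobutanoic acid | COc1cc(C(=O)[C@H](C)[C@H](C)C(=O)O)ccc1OCc1ccccc1 | intermediate |
| 6 | (2S,3S)-4-[4-(benzyloxy)-3-methoxyphenyl]-2,3-dimethylbutanoic acid | COc1cc(C[C@H](C)[C@H](C)C(=O)O)ccc1OCc1ccccc1 | intermediate |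
| 7 | (2S,3S)-4-[4-(benzyloxy)-3-methoxyphenyl]-2,3-dimethylbutan-1-ol | COc1cc(C[C@H](C)[C@H](C)CO)ccc1OCc1ccccc1 | intermediate |
| 8 | 1-(benzyloxy)-4-[(2S,3S)-4-iodo-2,3-dimethylbutyl]-2-methoxybenzene | COc1cc(C[C@H](C)[C@H](C)CI)ccc1OCc1ccccc1 | intermediate |
| 9 | 1-(4-hydroxy-3-methoxyphenyl)propan-1-one | CCC(=O)c1ccc(O)c(OC)c1 | starting material |
| 10 | 1-[4-(benzyloxy)-3-methoxyphenyl]propan-1-one | CCC(=O)c1ccc(OCc2ccccc2)c(OC)c1 | intermediate |
| 11 | (±)-1-[4-(benzyloxy)-3-methoxyphenyl]-2-bromopropan-1-one | CC(Br)C(=O)c1ccc(OCc2ccccc2)c(OC)c1 | intermediate |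
| 12 | 4-bromo-2,6-dimethoxyphenol | COc1cc(Br)cc(OC)c1O | starting material |
| 13 | (±)-1-[4-(benzyloxy)-3-methoxyphenyl]-2-(4-bromo-2,6-dimethoxyphenoxy)propan-1-one | COc1cc(Br)cc(OC)c1OC(C)C(=O)c1ccc(OCc2ccccc2)c(OC)c1 | intermediate |
| 14 | (1S,2S)-1-[4-(benzyloxy)-3-methoxyphenyl]-2-(4-bromo-2,6-dimethoxyphenoxy)propan-1-ol | COc1cc(Br)cc(OC)c1O[C@@H](C)[C@@H](O)c1ccc(OCc2ccccc2)c(OC)c1 | intermediate |
| 15 | 4,4''-di-O-benzyl ether of the target | COc1cc(C[C@H](C)[C@H](C)Cc2cc(OC)c(O[C@@H](C)[C@@H](O)c3ccc(OCc4ccccc4)c(OC)c3)c(OC)c2)ccc1OCc1ccccc1 | intermediate |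
| 16 | (+)-(7''S,8S,8'R,8''S)-4,4''-dihydroxy-3,3',3'',5'-tetramethoxy-4',8''-oxy-8,8'-sesquineolignan-7''-ol | COc1cc(C[C@H](C)[C@H](C)Cc2cc(OC)c(O[C@@H](C)[C@@H](O)c3ccc(O)c(OC)c3)c(OC)c2)ccc1O | target |

## Step count

- Total steps: 12.
- Longest linear sequence: 7 steps (Steps 2, 3, 4, 5, 6, 11, 12). Starting from compound 1 through Step 1 is also 7 steps.

## Three steps most likely to fail

1. **Step 10 (hydrogenative DKR).**
   - Risk: the matched/mismatched rate ratio may be too small, which would give erythro contamination. The hindered, electron-rich ketone may also be sluggish.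
   - Fallback: give up stereoconvergence and take C8'' from the chiral pool.
     - Mitsunobu reaction of 12 with methyl (R)-lactate proceeds with inversion to the (S)-2-aryloxypropanoate.
     - Conversion to the Weinreb amide and addition of the aryllithium from 4 gives enantiopure (S)-13.
     - Base-free, substrate-controlled Felkin reduction with L-Selectride then gives threo-14.

2. **Step 3 (Rh desymmetrising arylation).**
   - Risk: ee may reach only about 85–90%, or conversion may be poor with this electron-rich arylzinc. Any minor enantiomer becomes a remote diastereomer after Step 11 that is almost impossible to separate.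
   - Fallback: move the stereodetermining event to C–O bond formation.
     - Cinchona-alkaloid-catalysed methanolysis of 2 gives the hemiester.
     - Chemoselective BH3 reduction of the free acid and iodination follow, and ring A is then installed by the same B-alkyl Suzuki tactic.
     - The ester end is then taken through reduction and iodination to 8. This also removes the need for Step 4.

3. **Step 4 (ionic deoxygenation).**
   - Risk: C8 may partly epimerise through the enol or through E1/reprotonation of the benzylic cation. TFA may also cleave the aryl benzyl ether.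
   - Fallback: avoid cationic chemistry.
     - NaBH4 reduction gives the γ-aryl-γ-lactone.
     - Surface hydrogenolysis of the benzylic C–O bond (H2, Pd/C) follows, accepting loss of the benzyl group.
     - The phenol is then re-benzylated before the reduction to 7.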